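**Plan**

- Numbering: ring C1–C10 with Z‑C1=C10, HO–C2, E‑C4=C5; lactone O6–C12(=O)–C11(=C13)–C7; ester on O8. The enabling feature is the contiguous C6–C7–C8 triad: the trans‑fused γ‑lactone ring (O6, C6, C7, C11, C12) and the C8 oxygen are what anti opening of a trans‑7,8‑epoxide at C7 by a C11 carbanion tethered to O6 must give.
- Retrosynthetic cuts, in order: O8–acyl bond; C11=C13 (formaldehyde); C7–C11 together with the lactone ring (epoxide opening); C1–C2 (ten‑membered ring); C6–C7 (union of a C2–C6 enal with a C7–C10/C1 iodo enyne). The epoxy acid is made separately.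
- Forward: the fragments are joined at C6–C7, C7=C8 is epoxidised, the carbocycle is closed at C1–C2 by chromium‑mediated alkenyl iodide–aldehyde coupling, the lactone ring is then closed on the carbocycle, and methylenation, O8 acylation and desilylation finish the synthesis.
- Stereochemistry: C6 from (−)‑MIB‑controlled alkenylzinc addition; C7 and C8 from matched Sharpless epoxidation (C7 then inverted, C8 retained in the lactone closure); C2 from CBS reduction of the ring enone; side‑chain C2′/C3′ from Sharpless epoxidation.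
- Alkene geometry: Z‑C1=C10 from anti‑carbomagnesiation, E‑C4=C5 from syn‑carboalumination.

Key step: step 17

Remark: ring locants C1–C15 of the target are used for every intermediate; the (−)‑MIB addition is assumed to keep its usual Si‑face preference with enal 10; C11 of 25 forms as an epimer mixture, which is immaterial because C11 becomes trigonal in step 18.

**Route**

Step 1
Reactants: 1 prop-2-yn-1-ol
Product: 3 (Z)-3-iodo-2-methylprop-2-en-1-ol, via vinylmagnesium chelate 2 (not isolated)
Conditions: MeMgBr (3 equiv), CuI (10 mol%), THF, 0 °C to rt; then I2, −10 °C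
Reagents that add atoms: methylmagnesium bromide C[Mg]Br; iodine II
Why: Copper‑catalysed anti‑carbomagnesiation of the propargylic alkoxide puts methyl on the internal carbon and magnesium on the terminal carbon cis to CH2O (five‑membered chelate), and iodinolysis with retention should give the Z iodoalkene that becomes Z‑C1=C10 with C14 and C9.

Step 2
Reactants: 3 (Z)-3-iodo-2-methylprop-2-en-1-ol
Product: 4 (Z)-3-bromo-1-iodo-2-methylprop-1-ene
Conditions: CBr4, PPh3, CH2Cl2, 0 °C
Reagents that add atoms: carbon tetrabromide BrC(Br)(Br)Br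
Why: Appel bromination of the primary allylic alcohol proceeds by SN2 displacement of the oxyphosphonium group and leaves the alkenyl iodide and its geometry untouched.

Step 3
Reactants: 4 (Z)-3-bromo-1-iodo-2-methylprop-1-ene
Product: 5 (Z)-1-iodo-2-methylpent-1-en-4-yne
Conditions: HC≡CMgBr, CuBr·SMe2 (5 mol%), THF, 0 °C to rt
Reagents that add atoms: ethynylmagnesium bromide C#C[Mg]Br
Why: Copper‑catalysed substitution of a primary allylic bromide by an alkynyl Grignard reagent is a standard entry to skipped enynes; attack at the unhindered CH2 (C9) is expected and the alkenyl iodide is inert to the alkynylmetal.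

Step 4
Reactants: 6 tert-butyl(but-3-yn-1-yloxy)dimethylsilane
Product: 9 (E)-5-[(tert-butyldimethylsilyl)oxy]-3-methylpent-2-en-1-ol, via alkenyldimethylalane 7 (not isolated), via lithium alkenylalanate 8 (not isolated)
Conditions: Me3Al, Cp2ZrCl2 (25 mol%), CH2Cl2, rt; solvent change to hexane/THF; n-BuLi, −78 °C; (CH2O)n, to rt
Reagents that add atoms: trimethylaluminium C[Al](C)C; formaldehyde C=O
Why: Negishi zirconium‑catalysed carboalumination adds methyl and aluminium syn across the terminal alkyne (methyl to the internal carbon), and hydroxymethylation of the derived alanate with retention should give the E trisubstituted allylic alcohol carrying C2–C6 and C15.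

Step 5
Reactants: 9 (E)-5-[(tert-butyldimethylsilyl)oxy]-3-methylpent-2-en-1-ol
Product: 10 (E)-5-[(tert-butyldimethylsilyl)oxy]-3-methylpent-2-enal
Conditions: MnO2, CH2Cl2, rt
Reagents that add atoms: none
Why: MnO2 oxidises allylic alcohols selectively to enals under neutral conditions, which should preserve the E geometry and the silyl ether.

Step 6
Reactants: 5 (Z)-1-iodo-2-methylpent-1-en-4-yne; 10 (E)-5-[(tert-butyldimethylsilyl)oxy]-3-methylpent-2-enal
Product: 13 (3E,5S,6E,9Z)-1-[(tert-butyldimethylsilyl)oxy]-10-iodo-3,9-dimethyldeca-3,6,9-trien-5-ol, via alkenyldicyclohexylborane 11 (not isolated), via alkenyl(methyl)zinc 12 (not isolated)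
Conditions: Cy2BH, toluene, 0 °C to rt (on 5); Me2Zn, (−)-MIB (5 mol%), −78 °C; then 10, −20 to 0 °C
Reagents that add atoms: none
Why: syn‑Hydroboration of the terminal alkyne, boron‑to‑zinc transmetalation and amino‑alcohol‑catalysed 1,2‑addition of the E‑alkenylzinc to the enal form C6–C7 together with E‑C7=C8, and (−)‑MIB should direct attack to the Si face of the aldehyde to set C6 (S in 13).

Step 7
Reactants: 13 (3E,5S,6E,9Z)-1-[(tert-butyldimethylsilyl)oxy]-10-iodo-3,9-dimethyldeca-3,6,9-trien-5-ol
Product: 14 (3E,5R,6R,7R,9Z)-1-[(tert-butyldimethylsilyl)oxy]-6,7-epoxy-10-iodo-3,9-dimethyldeca-3,9-dien-5-ol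
Conditions: Ti(OiPr)4 (0.2 equiv), D-(−)-DIPT (0.25 equiv), t-BuOOH, 4 Å MS, CH2Cl2, −20 °C
Reagents that add atoms: tert-butyl hydroperoxide CC(C)(C)OO
Why: Sharpless asymmetric epoxidation in its matched (fast kinetic‑resolution) manifold: with the D‑tartrate this carbinol presents C7=C8 for oxygen delivery anti to the C6 substituent, giving the erythro trans‑epoxide (ring C7 R, C8 R; the C6 descriptor changes from S to R by priority only), whereas the trisubstituted C4=C5 bond is mismatched for this tartrate and hindered by its cis methyl group and the iodoalkene is not allylic to the hydroxyl.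

Step 8
Reactants: 14 (3E,5R,6R,7R,9Z)-1-[(tert-butyldimethylsilyl)oxy]-6,7-epoxy-10-iodo-3,9-dimethyldeca-3,9-dien-5-ol
Product: 15 4-methoxybenzyl ether of 14 at the C5 oxygen (ring O6)
Conditions: NaH, PMBCl, Bu4NI (cat.), THF/DMF, 0 °C
Reagents that add atoms: 4-methoxybenzyl chloride COc1ccc(CCl)cc1
Why: Williamson etherification of the sodium alkoxide; in aprotic medium with an activated benzylic halide O‑alkylation should outrun Payne rearrangement of the epoxy alkoxide.

Step 9
Reactants: 15 4-methoxybenzyl ether of 14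
Product: 16 (3E,5R,6S,7R,9Z)-6,7-epoxy-10-iodo-5-[(4-methoxybenzyl)oxy]-3,9-dimethyldeca-3,9-dien-1-ol
Conditions: TBAF, THF, 0 °C to rt
Reagents that add atoms: none
Why: Fluoride cleaves the primary silyl ether by Si–F bond formation without affecting the PMB ether, the epoxide or the alkenyl iodide.

Step 10
Reactants: 16 (3E,5R,6S,7R,9Z)-6,7-epoxy-10-iodo-5-[(4-methoxybenzyl)oxy]-3,9-dimethyldeca-3,9-dien-1-ol
Product: 17 (3E,5R,6S,7R,9Z)-6,7-epoxy-10-iodo-5-[(4-methoxybenzyl)oxy]-3,9-dimethyldeca-3,9-dienal
Conditions: Dess–Martin periodinane, pyridine, CH2Cl2, 0 °C; used at once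
Reagents that add atoms: none
Why: Dess–Martin oxidation under pyridine buffering converts the homoallylic alcohol to the β,γ‑unsaturated aldehyde without a base strong enough to move C4=C5 into conjugation.

Step 11
Reactants: 17 (3E,5R,6S,7R,9Z)-6,7-epoxy-10-iodo-5-[(4-methoxybenzyl)oxy]-3,9-dimethyldeca-3,9-dienal
Product: 18 (6R,7S,8R)-7,8-epoxy-6-[(4-methoxybenzyl)oxy]-4,10-dimethylcyclodeca-1(10)Z,4E-dien-2-ol (both C2 epimers)
Conditions: CrCl2 (8 equiv), NiCl2 (2 mol%), DMSO, rt, 2 mM, syringe-pump addition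
Reagents that add atoms: none
Why: Nozaki–Hiyama–Kishi reaction: nickel‑catalysed activation of the alkenyl iodide, transmetalation to chromium and addition of the alkenylchromium species to the aldehyde under high dilution close the ten‑membered ring at C1–C2 with retention of the Z geometry and tolerate epoxide and ethers; both C2 epimers are taken on because C2 is reset in steps 12 and 13.

Step 12
Reactants: 18 macrocyclic C2 alcohols
Product: 19 (6R,7S,8R)-7,8-epoxy-6-[(4-methoxybenzyl)oxy]-4,10-dimethylcyclodeca-1(10)Z,4E-dien-2-one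
Conditions: Dess–Martin periodinane, pyridine, CH2Cl2, 0 °C
Reagents that add atoms: none
Why: Dess–Martin oxidation converges both allylic alcohol epimers on one enone under non‑basic conditions that should not isomerise the skipped C4=C5 bond.

Step 13
Reactants: 19 macrocyclic enone
Product: 20 (2S,6R,7S,8R)-7,8-epoxy-6-[(4-methoxybenzyl)oxy]-4,10-dimethylcyclodeca-1(10)Z,4E-dien-2-ol
Conditions: (R)-Me-CBS oxazaborolidine (20 mol%), catecholborane, toluene, −78 °C
Reagents that add atoms: none
Why: Corey–Bakshi–Shibata reduction: the ketone binds with the alkenyl arm (C1=C10) as the large and CH2‑3 as the small substituent, so the R catalyst (which gives S alcohols from aryl and alkenyl alkyl ketones of this priority pattern) should deliver hydride to give the 2S allylic alcohol.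

Step 14
Reactants: 20 (2S)-allylic alcohol
Product: 21 (2S,6R,7S,8R)-2-[(tert-butyldimethylsilyl)oxy]-7,8-epoxy-6-[(4-methoxybenzyl)oxy]-4,10-dimethylcyclodeca-1(10)Z,4E-diene
Conditions: TBSCl, imidazole, DMF, rt
Reagents that add atoms: tert-butyldimethylsilyl chloride CC(C)(C)[Si](C)(C)Cl
Why: Silylation of the secondary allylic alcohol with TBSCl/imidazole avoids Lewis‑acidic silyl triflates that could open the epoxide.

Step 15
Reactants: 21 O2-silyl O6-PMB macrocycle
Product: 22 (2S,6R,7R,8R)-2-[(tert-butyldimethylsilyl)oxy]-7,8-epoxy-4,10-dimethylcyclodeca-1(10)Z,4E-dien-6-ol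
Conditions: DDQ, CH2Cl2/pH 7 phosphate buffer, 0 °C
Reagents that add atoms: none
Why: DDQ oxidises the electron‑rich PMB ether to the oxocarbenium ion, which water cleaves to 4‑methoxybenzaldehyde and the free C6 alcohol; the buffered medium should spare the silyl ether, the epoxide and the trisubstituted alkenes.

Step 16
Reactants: 22 macrocyclic epoxy alcohol; 23 diethylphosphonoacetic acid
Product: 24 (2S,6R,7S,8R)-2-[(tert-butyldimethylsilyl)oxy]-7,8-epoxy-4,10-dimethylcyclodeca-1(10)Z,4E-dien-6-yl 2-(diethoxyphosphoryl)acetate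
Conditions: DCC, DMAP (cat.), CH2Cl2, 0 °C to rt
Reagents that add atoms: none
Why: Steglich esterification (DCC activation, DMAP acyl transfer) acylates the hindered secondary alcohol under conditions too weakly basic to deprotonate the phosphonoacetate or to trigger Payne rearrangement.

Step 17
Reactants: 24 O6 phosphonoacetate of the ten-membered 7,8-epoxide
Product: 25 (2S,6R,7R,8R)-2-[(tert-butyldimethylsilyl)oxy]-11-(diethoxyphosphoryl)-8-hydroxy-13-norgermacra-1(10)Z,4E-dien-12,6-olide (C11 epimers)
Conditions: NaH (1.1 equiv), THF, 0 °C to 50 °C; aq. NH4Cl quench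
Reagents that add atoms: none
Why: NaH removes the proton flanked by P=O and C=O, and the sodium carbanion, held on O6, attacks the adjacent epoxide carbon C7 from the face opposite the C7–O bond (intramolecular SN2), forming C7–C11 and the γ‑lactone while the epoxide oxygen leaves as the C8 alkoxide, which is then quenched by the more acidic C11–H so that the resting state is the phosphonate‑stabilised lactone enolate. The closest known reaction types are the intermolecular opening of epoxides by phosphonoacetate carbanions that leads to α‑phosphono‑γ‑lactones and the intramolecular alkylation of stabilised carbanions by epoxides. The five‑membered lactone (O6, C12, C11, C7, C6) closes in the 5‑exo‑tet mode, the breaking C7–O bond lying outside the new ring. C7 is set by inversion under control of the epoxide configuration, C8 keeps its oxygen and configuration, and because O6 and the epoxide oxygen are erythro, backside entry at C7 necessarily gives the trans ring fusion (H6 and H7 anti). The step needs attack at C7 and not at C8: the two‑atom tether from O6 makes C7 the 5‑exo terminus, whereas C8 would demand a 6‑endo closure with a strained trajectory. One equivalent of base and a buffered quench should keep the free C8 hydroxyl from relactonising onto C12.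

Step 18
Reactants: 25 α-phosphono lactone
Product: 26 (2S,6R,7R,8R)-2-[(tert-butyldimethylsilyl)oxy]-8-hydroxygermacra-1(10)Z,4E,11(13)-trien-12,6-olide
Conditions: K2CO3, 37% aq. HCHO, THF, 0 °C
Reagents that add atoms: formaldehyde C=O
Why: Horner–Wadsworth–Emmons reaction: carbonate deprotonates C11 (both epimers converge), the carbanion adds to formaldehyde and the oxaphosphetane collapses to the exocyclic C11=C13 alkene with loss of diethyl phosphate; low temperature and short contact should prevent relactonisation by the free 8‑OH.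

Step 19
Reactants: 27 (E)-but-2-enal
Product: 28 (Z)-2-iodobut-2-enal
Conditions: I2, K2CO3, DMAP (cat.), THF/H2O, rt
Reagents that add atoms: iodine II
Why: α‑Iodination through conjugate addition of DMAP, iodination of the resulting enolate and elimination of DMAP should give the iodoenal with methyl trans to the formyl group (Z), the thermodynamically favoured isomer.

Step 20
Reactants: 28 (Z)-2-iodobut-2-enal
Product: 29 (Z)-2-iodobut-2-en-1-ol
Conditions: NaBH4, CeCl3·7H2O, MeOH, 0 °C
Reagents that add atoms: none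
Why: Luche conditions give clean 1,2‑reduction of the enal to the allylic alcohol without touching the alkenyl iodide.

Step 21
Reactants: 29 (Z)-2-iodobut-2-en-1-ol
Product: 30 tert-butyl{[(Z)-2-iodobut-2-en-1-yl]oxy}dimethylsilane
Conditions: TBSCl, imidazole, CH2Cl2, rt
Reagents that add atoms: tert-butyldimethylsilyl chloride CC(C)(C)[Si](C)(C)Cl
Why: Standard silylation of the primary alcohol; this silyl ether stays as the protecting group of the side‑chain hydroxymethyl until the last step.

Step 22
Reactants: 30 tert-butyl{[(Z)-2-iodobut-2-en-1-yl]oxy}dimethylsilane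
Product: 32 (E)-2-{[(tert-butyldimethylsilyl)oxy]methyl}but-2-en-1-ol, via alkenyllithium 31 (not isolated)
Conditions: t-BuLi (2.1 equiv), Et2O, −78 °C; then HCHO (from cracked paraformaldehyde), −78 to 0 °C
Reagents that add atoms: formaldehyde C=O
Why: Iodine–lithium exchange proceeds with retention of alkene geometry and the alkenyllithium adds to formaldehyde at −78 °C, where silyl migration from oxygen to carbon is slow, so the new carbinol arm ends up cis to the methyl group.

Step 23
Reactants: 32 (E)-2-{[(tert-butyldimethylsilyl)oxy]methyl}but-2-en-1-ol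
Product: 33 [(2R,3R)-2-{[(tert-butyldimethylsilyl)oxy]methyl}-3-methyloxiran-2-yl]methanol
Conditions: Ti(OiPr)4 (0.1 equiv), L-(+)-DET (0.12 equiv), t-BuOOH, 4 Å MS, CH2Cl2, −20 °C
Reagents that add atoms: tert-butyl hydroperoxide CC(C)(C)OO
Why: Sharpless asymmetric epoxidation of the primary allylic alcohol: with L‑(+)‑tartrate oxygen is delivered to the alkene face that gives the (2R,3R) epoxy alcohol, and the alkene geometry places the methyl group cis to the carbinol arm that becomes the carboxyl group.

Step 24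
Reactants: 33 [(2R,3R)-2-{[(tert-butyldimethylsilyl)oxy]methyl}-3-methyloxiran-2-yl]methanol
Product: 34 (2R,3R)-2-{[(tert-butyldimethylsilyl)oxy]methyl}-3-methyloxirane-2-carboxylic acid
Conditions: TEMPO (cat.), PhI(OAc)2, MeCN/pH 7 buffer, rt
Reagents that add atoms: water O
Why: TEMPO/PhI(OAc)2 oxidation takes the primary alcohol through the aldehyde hydrate to the carboxylic acid at neutral pH, which the epoxide and the silyl ether should tolerate; the quaternary C2′ cannot epimerise.

Step 25
Reactants: 26 8-hydroxy α-methylene lactone; 34 (2R,3R)-2-{[(tert-butyldimethylsilyl)oxy]methyl}-3-methyloxirane-2-carboxylic acid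
Product: 35 bis(tert-butyldimethylsilyl) ether of the target (silyl on O2 and on the side-chain CH2O)
Conditions: 2,4,6-trichlorobenzoyl chloride, Et3N, DMAP, toluene, rt
Reagents that add atoms: none
Why: Yamaguchi esterification: DMAP attacks the mixed anhydride at the less shielded epoxy acyl carbon and the acylpyridinium acylates the only free hydroxyl (O8) without disturbing the α‑methylene lactone.

Step 26
Reactants: 35 bis-silyl ether of the target
Product: 36 (2S,6R,7R,8R)-2-hydroxy-8-{[(2R,3R)-2-(hydroxymethyl)-3-methyloxirane-2-carbonyl]oxy}germacra-1(10)Z,4E,11(13)-trien-12,6-olide (CNP0268432.6)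
Conditions: HF·pyridine, pyridine, THF, 0 °C to rt
Reagents that add atoms: none
Why: Buffered HF·pyridine removes the primary and the secondary allylic silyl ether by Si–F bond formation while the glycidic ester, the α‑methylene lactone and the allylic alcohol should survive, giving the target.

**Compound list**

1 | prop-2-yn-1-ol | C#CCO | starting material
2 | bromomagnesium (Z)-3-(bromomagnesio)-2-methylprop-2-en-1-olate (vinylmagnesium chelate) | Br[Mg]/C=C(C)\CO[Mg]Br | intermediate (not isolated)
3 | (Z)-3-iodo-2-methylprop-2-en-1-ol | OC/C(C)=C\I | intermediate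
4 | (Z)-3-bromo-1-iodo-2-methylprop-1-ene | BrC/C(C)=C\I | intermediate
5 | (Z)-1-iodo-2-methylpent-1-en-4-yne | C#CC/C(C)=C\I | intermediate
6 | tert-butyl(but-3-yn-1-yloxy)dimethylsilane | C#CCCO[Si](C)(C)C(C)(C)C | starting material
7 | {(E)-4-[(tert-butyldimethylsilyl)oxy]-2-methylbut-1-en-1-yl}dimethylalane | C[Al](C)/C=C(\C)CCO[Si](C)(C)C(C)(C)C | intermediate (not isolated)
8 | lithium butyl{(E)-4-[(tert-butyldimethylsilyl)oxy]-2-methylbut-1-en-1-yl}dimethylaluminate | [Li+].CCCC[Al-](C)(C)/C=C(\C)CCO[Si](C)(C)C(C)(C)C | intermediate (not isolated)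
9 | (E)-5-[(tert-butyldimethylsilyl)oxy]-3-methylpent-2-en-1-ol | OC/C=C(\C)CCO[Si](C)(C)C(C)(C)C | intermediate
10 | (E)-5-[(tert-butyldimethylsilyl)oxy]-3-methylpent-2-enal | O=C/C=C(\C)CCO[Si](C)(C)C(C)(C)C | intermediate
11 | dicyclohexyl[(1E,4Z)-5-iodo-4-methylpenta-1,4-dien-1-yl]borane | I/C=C(C)\C/C=C/B(C1CCCCC1)C1CCCCC1 | intermediate (not isolated)
12 | methyl[(1E,4Z)-5-iodo-4-methylpenta-1,4-dien-1-yl]zinc | I/C=C(C)\C/C=C/[Zn]C | intermediate (not isolated)
13 | (3E,5S,6E,9Z)-1-[(tert-butyldimethylsilyl)oxy]-10-iodo-3,9-dimethyldeca-3,6,9-trien-5-ol (chain C5 = ring C6) | I/C=C(C)\C/C=C/[C@H](O)/C=C(\C)CCO[Si](C)(C)C(C)(C)C | intermediate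
14 | (3E,5R,6R,7R,9Z)-1-[(tert-butyldimethylsilyl)oxy]-6,7-epoxy-10-iodo-3,9-dimethyldeca-3,9-dien-5-ol (chain C5, C6, C7 = ring C6, C7, C8; erythro, trans-epoxide) | I/C=C(C)\C[C@H]1O[C@@H]1[C@H](O)/C=C(\C)CCO[Si](C)(C)C(C)(C)C | intermediate
15 | 4-methoxybenzyl ether of 14 at the carbinol oxygen (stereocentres unchanged; descriptors 5R,6S,7R) | I/C=C(C)\C[C@H]1O[C@@H]1[C@H](OCc1ccc(OC)cc1)/C=C(\C)CCO[Si](C)(C)C(C)(C)C | intermediate
16 | (3E,5R,6S,7R,9Z)-6,7-epoxy-10-iodo-5-[(4-methoxybenzyl)oxy]-3,9-dimethyldeca-3,9-dien-1-ol | I/C=C(C)\C[C@H]1O[C@@H]1[C@H](OCc1ccc(OC)cc1)/C=C(\C)CCO | intermediate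
17 | (3E,5R,6S,7R,9Z)-6,7-epoxy-10-iodo-5-[(4-methoxybenzyl)oxy]-3,9-dimethyldeca-3,9-dienal | I/C=C(C)\C[C@H]1O[C@@H]1[C@H](OCc1ccc(OC)cc1)/C=C(\C)CC=O | intermediate
18 | (6R,7S,8R)-7,8-epoxy-6-[(4-methoxybenzyl)oxy]-4,10-dimethylcyclodeca-1(10)Z,4E-dien-2-ol, both C2 epimers (ring locants of the target) | COc1ccc(CO[C@@H]2/C=C(\C)CC(O)/C=C(/C)C[C@H]3O[C@H]23)cc1 | intermediate
19 | (6R,7S,8R)-7,8-epoxy-6-[(4-methoxybenzyl)oxy]-4,10-dimethylcyclodeca-1(10)Z,4E-dien-2-one | COc1ccc(CO[C@@H]2/C=C(\C)CC(=O)/C=C(/C)C[C@H]3O[C@H]23)cc1 | intermediate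
20 | (2S,6R,7S,8R)-7,8-epoxy-6-[(4-methoxybenzyl)oxy]-4,10-dimethylcyclodeca-1(10)Z,4E-dien-2-ol | COc1ccc(CO[C@@H]2/C=C(\C)C[C@H](O)/C=C(/C)C[C@H]3O[C@H]23)cc1 | intermediate
21 | (2S,6R,7S,8R)-2-[(tert-butyldimethylsilyl)oxy]-7,8-epoxy-6-[(4-methoxybenzyl)oxy]-4,10-dimethylcyclodeca-1(10)Z,4E-diene | COc1ccc(CO[C@@H]2/C=C(\C)C[C@H](O[Si](C)(C)C(C)(C)C)/C=C(/C)C[C@H]3O[C@H]23)cc1 | intermediate
22 | (2S,6R,7R,8R)-2-[(tert-butyldimethylsilyl)oxy]-7,8-epoxy-4,10-dimethylcyclodeca-1(10)Z,4E-dien-6-ol | O[C@@H]1/C=C(\C)C[C@H](O[Si](C)(C)C(C)(C)C)/C=C(/C)C[C@H]2O[C@H]12 | intermediate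
23 | diethylphosphonoacetic acid [2-(diethoxyphosphoryl)acetic acid] | CCOP(=O)(CC(=O)O)OCC | starting material
24 | (2S,6R,7S,8R)-2-[(tert-butyldimethylsilyl)oxy]-7,8-epoxy-4,10-dimethylcyclodeca-1(10)Z,4E-dien-6-yl 2-(diethoxyphosphoryl)acetate | CCOP(=O)(OCC)CC(=O)O[C@@H]1/C=C(\C)C[C@H](O[Si](C)(C)C(C)(C)C)/C=C(/C)C[C@H]2O[C@H]12 | intermediate
25 | (2S,6R,7R,8R)-2-[(tert-butyldimethylsilyl)oxy]-11-(diethoxyphosphoryl)-8-hydroxy-13-norgermacra-1(10)Z,4E-dien-12,6-olide, trans-fused lactone, C11 epimers | CCOP(=O)(OCC)C1C(=O)O[C@@H]2/C=C(\C)C[C@H](O[Si](C)(C)C(C)(C)C)/C=C(/C)C[C@@H](O)[C@@H]12 | intermediate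
26 | (2S,6R,7R,8R)-2-[(tert-butyldimethylsilyl)oxy]-8-hydroxygermacra-1(10)Z,4E,11(13)-trien-12,6-olide | C=C1C(=O)O[C@@H]2/C=C(\C)C[C@H](O[Si](C)(C)C(C)(C)C)/C=C(/C)C[C@@H](O)[C@@H]12 | intermediate
27 | (E)-but-2-enal | C/C=C/C=O | starting material
28 | (Z)-2-iodobut-2-enal | C/C=C(\I)C=O | intermediate
29 | (Z)-2-iodobut-2-en-1-ol | C/C=C(\I)CO | intermediate
30 | tert-butyl{[(Z)-2-iodobut-2-en-1-yl]oxy}dimethylsilane | C/C=C(\I)CO[Si](C)(C)C(C)(C)C | intermediate
31 | (E)-{1-[(tert-butyldimethylsilyl)oxy]but-2-en-2-yl}lithium | C/C=C(\[Li])CO[Si](C)(C)C(C)(C)C | intermediate (not isolated)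
32 | (E)-2-{[(tert-butyldimethylsilyl)oxy]methyl}but-2-en-1-ol | C/C=C(\CO)CO[Si](C)(C)C(C)(C)C | intermediate
33 | [(2R,3R)-2-{[(tert-butyldimethylsilyl)oxy]methyl}-3-methyloxiran-2-yl]methanol | OC[C@]1(CO[Si](C)(C)C(C)(C)C)O[C@@H]1C | intermediate
34 | (2R,3R)-2-{[(tert-butyldimethylsilyl)oxy]methyl}-3-methyloxirane-2-carboxylic acid | OC(=O)[C@]1(CO[Si](C)(C)C(C)(C)C)O[C@@H]1C | intermediate
35 | bis(tert-butyldimethylsilyl) ether of the target (O2 and side-chain CH2O) | C=C1C(=O)O[C@@H]2/C=C(\C)C[C@H](O[Si](C)(C)C(C)(C)C)/C=C(/C)C[C@@H](OC(=O)[C@]3(CO[Si](C)(C)C(C)(C)C)O[C@@H]3C)[C@@H]12 | intermediate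
36 | (2S,6R,7R,8R)-2-hydroxy-8-{[(2R,3R)-2-(hydroxymethyl)-3-methyloxirane-2-carbonyl]oxy}germacra-1(10)Z,4E,11(13)-trien-12,6-olide (CNP0268432.6) | C=C1C(=O)O[C@@H]2/C=C(\C)C[C@H](O)/C=C(/C)C[C@@H](OC(=O)[C@]3(CO)O[C@@H]3C)[C@@H]12 | target

**Step count**

Total: 26 steps. Longest linear sequence: 18 steps (steps 1–3, 6–18, 25, 26).

**Steps most likely to fail**

1. Step 11 (ring closure). What may go wrong: the alkenylchromium species may not reach the aldehyde within the same molecule, so that oligomerisation, protodeiodination or drift of the β,γ‑unsaturated aldehyde into conjugation overtake closure of the strained ring. The fallback closes the ring by olefin metathesis at C1=C10 in place of carbonyl addition at C1–C2; it sets out from 17 and returns at 18. Vinylmagnesium bromide adds to 17 at −78 °C to give the vinyl carbinol F1. Pd(PPh3)4 with Bu3SnH then removes the iodine to give the diene carbinol F2. Ring‑closing metathesis with second‑generation Grubbs catalyst in dilute toluene closes C1=C10 with loss of ethene, the ring size enforcing the cis (Z) geometry, and gives 18.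

2. Step 17 (lactone closure). What may go wrong: the stabilised, encumbered phosphonate carbanion may open the epoxide too slowly, so that on heating acyl transfer to the liberated C8 alkoxide, relactonisation towards O8 or base‑induced elimination of the epoxide compete. The fallback uses a malonate tether and decarboxylative methylenation; it sets out from 22 and returns at 26. Heating 22 with Meldrum's acid in toluene gives the O6 malonic half ester F3. LiHMDS (2.2 equiv) forms the carboxylate enolate, a smaller and more nucleophilic carbanion, which should open the epoxide at C7 in the same 5‑exo, anti manner to give the α‑carboxy trans‑lactone F4. Aqueous HCHO with Et2NH (Mannich reaction with decarboxylative elimination) then gives 26 directly.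

3. Step 13 (C2 carbinol). What may go wrong: poor facial selectivity if the preferred conformation of the ten‑membered enone shields the face that the catalyst must reach. The fallback relies on substrate control followed by inversion; it sets out from 19 and returns at 20. Luche reduction (NaBH4, CeCl3·7H2O, MeOH, −78 °C) delivers hydride from the exposed face of the ring. Should this give the 2R alcohol F5, Mitsunobu esterification with 4‑nitrobenzoic acid (PPh3, DIAD) inverts C2 to the 2S 4‑nitrobenzoate F6, and methanolysis (K2CO3, MeOH) gives 20.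

Further compounds
F1 | step 11 | (5E,7R,8S,9R,11Z)-8,9-epoxy-12-iodo-7-[(4-methoxybenzyl)oxy]-5,11-dimethyldodeca-1,5,11-trien-3-ol (vinyl carbinol of 17, C3 epimers) | I/C=C(C)\C[C@H]1O[C@@H]1[C@H](OCc1ccc(OC)cc1)/C=C(\C)CC(O)C=C
F2 | step 11 | (5E,7R,8S,9R)-8,9-epoxy-7-[(4-methoxybenzyl)oxy]-5,11-dimethyldodeca-1,5,11-trien-3-ol (des-iodo diene carbinol) | C=C(C)C[C@H]1O[C@@H]1[C@H](OCc1ccc(OC)cc1)/C=C(\C)CC(O)C=C
F3 | step 17 | O6 malonic half ester of 22: 3-oxo-3-{[(2S,6R,7S,8R)-2-[(tert-butyldimethylsilyl)oxy]-7,8-epoxy-4,10-dimethylcyclodeca-1(10)Z,4E-dien-6-yl]oxy}propanoic acid | OC(=O)CC(=O)O[C@@H]1/C=C(\C)C[C@H](O[Si](C)(C)C(C)(C)C)/C=C(/C)C[C@H]2O[C@H]12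
F4 | step 17 | (2S,6R,7R,8R)-2-[(tert-butyldimethylsilyl)oxy]-8-hydroxy-12-oxo-13-norgermacra-1(10)Z,4E-dien-12,6-olide-11-carboxylic acid (α-carboxy trans-lactone, C11 epimers) | OC(=O)C1C(=O)O[C@@H]2/C=C(\C)C[C@H](O[Si](C)(C)C(C)(C)C)/C=C(/C)C[C@@H](O)[C@@H]12
F5 | step 13 | (2R,6R,7S,8R)-7,8-epoxy-6-[(4-methoxybenzyl)oxy]-4,10-dimethylcyclodeca-1(10)Z,4E-dien-2-ol (C2 epimer of 20) | COc1ccc(CO[C@@H]2/C=C(\C)C[C@@H](O)/C=C(/C)C[C@H]3O[C@H]23)cc1
F6 | step 13 | (2S,6R,7S,8R)-7,8-epoxy-6-[(4-methoxybenzyl)oxy]-4,10-dimethylcyclodeca-1(10)Z,4E-dien-2-yl 4-nitrobenzoate | COc1ccc(CO[C@@H]2/C=C(\C)C[C@H](OC(=O)c3ccc(cc3)[N+](=O)[O-])/C=C(/C)C[C@H]4O[C@H]24)cc1
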